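**Plan**
- Retrosynthesis: the two C5/C5' O–CH3 bonds are cut first (catechols back to guaiacols), then the two C3–Br bonds, then the central CH2–CH2 bond via a stilbene C=C back to the aldehyde carbons of two vanillin units.
- Forward: vanillin is O-benzylated, coupled aldehyde-to-aldehyde (McMurry) to join the two-carbon chain, and hydrogenated, which saturates the alkene and frees both phenols before any bromine is present.
- Both rings are then brominated in one flask and the methyl ethers are removed last; no ring is formed anywhere, both benzene rings come intact from vanillin.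
- Enabling feature: in each ring the brominated carbon C3 is ortho to the C4 oxygen and meta to the bridge carbon C1. With C4–OH free, C5–O capped as OMe and C1 occupying the para position, C3 is the only carbon a phenol-directed bromination can reach.
- Stereochemistry: none to set; the E/Z geometry of the stilbene is erased by hydrogenation.

Key step: step 4

Remark: the target has no stereocentre and no stereogenic double bond, so it is a single achiral compound and no enantiocontrol is required.

**Step 1**
Reactants: 1 vanillin (4-hydroxy-3-methoxybenzaldehyde); 2 benzyl bromide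
Product: 3 4-(benzyloxy)-3-methoxybenzaldehyde
Conditions: BnBr (1.1 equiv), K2CO3 (1.5 equiv), DMF, 60 °C
Reagents that add atoms: benzyl bromide, BrCc1ccccc1
Why: Williamson ether synthesis, in which the acidic vanillin phenol is deprotonated by carbonate and displaces bromide from the benzylic halide by SN2 while the aldehyde is untouched.

**Step 2**
Reactants: 3 4-(benzyloxy)-3-methoxybenzaldehyde (two molecules)
Product: 4 (E)-1,2-bis[4-(benzyloxy)-3-methoxyphenyl]ethene
Conditions: TiCl4, Zn dust, THF, 0 °C → reflux
Reagents that add atoms: none
Why: McMurry coupling, in which low-valent titanium reductively joins two aryl aldehyde carbons and removes both oxygens at reflux to give mainly the E-stilbene; aryl benzyl and methyl ethers tolerate the reagent and the alkene geometry is irrelevant because the next step saturates it.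

**Step 3**
Reactants: 4 (E)-1,2-bis[4-(benzyloxy)-3-methoxyphenyl]ethene
Product: 6 4,4'-(ethane-1,2-diyl)bis(2-methoxyphenol), via bis(benzyl ether) bibenzyl 5 (not isolated)
Conditions: H2 (1 atm), 10% Pd/C, THF/MeOH, rt
Reagents that add atoms: none
Why: Heterogeneous catalytic hydrogenation saturates the stilbene double bond and hydrogenolysis then cleaves both benzylic C–O bonds, while aryl methyl ethers and the new CH2–CH2 bond are inert; doing this before bromination means no aryl bromide ever meets Pd/H2.

**Step 4**
Reactants: 6 4,4'-(ethane-1,2-diyl)bis(2-methoxyphenol); 7 N-bromosuccinimide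
Product: 9 4,4'-(ethane-1,2-diyl)bis(2-bromo-6-methoxyphenol), via monobromide 8 (not isolated)
Conditions: NBS (2.05 equiv, added slowly), i-Pr2NH (0.2 equiv), CH2Cl2, 0 °C → rt, dark
Reagents that add atoms: N-bromosuccinimide, O=C1CCC(=O)N1Br
Why: Diisopropylamine is brominated by NBS to N-bromodiisopropylamine, which hydrogen-bonds to the phenolic OH (or pairs with the ammonium phenoxide) and passes Br+ to the neighbouring ring carbon through a cyclic transition state; the ortho σ-complex then loses its proton and returns the amine. This is the amine-catalysed ortho-bromination of phenols with NBS, a known electrophilic aromatic substitution, run here on both rings in one flask. No ring is closed and no stereocentre is formed. The step needs C3 (ortho to C4–OH) to win over C2 (para to C5–OMe, next to the bridge) on both rings: the para position of each phenol is the substituted bridge carbon C1 and the other ortho carbon C5 carries OMe, so C3 is the only position the phenol or phenoxide activates, and delivery from the oxygen-bound N–Br reagent reaches no other carbon. Once one bromine is in, the remaining ring C–H positions are meta to the hydroxyl and the ring is deactivated, so each ring should stop at the monobromide and the second ring reacts independently of the first. Low temperature, exclusion of light and slow NBS addition should suppress radical bromination of the benzylic CH2 groups.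

**Step 5**
Reactants: 9 4,4'-(ethane-1,2-diyl)bis(2-bromo-6-methoxyphenol)
Product: 11 5,5'-(ethane-1,2-diyl)bis(3-bromobenzene-1,2-diol), via bis(bromodioxaborole) 10 (not isolated)
Conditions: BBr3 (6 equiv), CH2Cl2, −78 °C → rt, Ar; then ice-water, degassed dilute HCl work-up
Reagents that add atoms: boron tribromide, BrB(Br)Br (its boron and bromine sit only in intermediate 10; target 11 gains nothing but hydrogen from the aqueous quench)
Why: Lewis-acid aryl methyl ether cleavage, in which BBr3 binds the phenol and the methoxy oxygen, bromide attacks the O-methyl carbon by SN2 to release bromomethane, and water hydrolyses the cyclic aryl borate; aryl bromides and the bibenzyl bridge are inert to BBr3, and the acidic oxygen-free work-up protects the air-sensitive catechol.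

**Compound list**
1 | vanillin (4-hydroxy-3-methoxybenzaldehyde) | COc1cc(C=O)ccc1O | starting material
2 | benzyl bromide | BrCc1ccccc1 | starting material
3 | 4-(benzyloxy)-3-methoxybenzaldehyde | COc1cc(C=O)ccc1OCc1ccccc1 | intermediate
4 | (E)-1,2-bis[4-(benzyloxy)-3-methoxyphenyl]ethene | COc1cc(/C=C/c2ccc(OCc3ccccc3)c(OC)c2)ccc1OCc1ccccc1 | intermediate
5 | 1,2-bis[4-(benzyloxy)-3-methoxyphenyl]ethane | COc1cc(CCc2ccc(OCc3ccccc3)c(OC)c2)ccc1OCc1ccccc1 | intermediate (not isolated)
6 | 4,4'-(ethane-1,2-diyl)bis(2-methoxyphenol) | COc1cc(CCc2ccc(O)c(OC)c2)ccc1O | intermediate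
7 | N-bromosuccinimide | O=C1CCC(=O)N1Br | starting material
8 | 2-bromo-4-[2-(4-hydroxy-3-methoxyphenyl)ethyl]-6-methoxyphenol | COc1cc(CCc2cc(Br)c(O)c(OC)c2)ccc1O | intermediate (not isolated)
9 | 4,4'-(ethane-1,2-diyl)bis(2-bromo-6-methoxyphenol) | COc1cc(CCc2cc(Br)c(O)c(OC)c2)cc(Br)c1O | intermediate
10 | 1,2-bis(2,4-dibromo-1,3,2-benzodioxaborol-6-yl)ethane | Brc1cc(CCc2cc(Br)c3OB(Br)Oc3c2)cc2OB(Br)Oc12 | intermediate (not isolated)
11 | 5,5'-(ethane-1,2-diyl)bis(3-bromobenzene-1,2-diol) | Oc1cc(CCc2cc(O)c(O)c(Br)c2)cc(Br)c1O | target

Total step count: 5
Longest linear sequence: 5 steps (from vanillin 1)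

**Steps most likely to fail**

Step 4. The risk is loss of regiocontrol: attack para to the methoxy group on the carbon next to the bridge, uneven bromination of the two rings, or radical bromination at the benzylic CH2 groups. The fallback replaces electrophilic substitution by directed ortho-metalation and sets out from 6. Both phenols are capped with MOMCl and i-Pr2NEt in CH2Cl2 to give 1,2-bis[3-methoxy-4-(methoxymethoxy)phenyl]ethane F1. Lithiation with n-BuLi/TMEDA in THF at 0 °C should take place on each ring at the only C–H ortho to the stronger OMOM director. A quench with 1,2-dibromotetrachloroethane should then give 1,2-bis[3-bromo-5-methoxy-4-(methoxymethoxy)phenyl]ethane F2. Acetal cleavage with HCl in MeOH returns the route at 9.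

Step 2. The risk is stalling after carbon–carbon bond formation (incomplete deoxygenation), competing simple reduction of the aldehyde, or Lewis-acid loss of benzyl ethers. The fallback builds the alkene by Horner–Wadsworth–Emmons olefination and sets out from 3. NaBH4 in MeOH gives (4-benzyloxy-3-methoxyphenyl)methanol F3, and SOCl2 in CH2Cl2 converts it to 1-(benzyloxy)-4-(chloromethyl)-2-methoxybenzene F4. A Michaelis–Arbuzov reaction with P(OEt)3 at 130 °C gives diethyl (4-benzyloxy-3-methoxybenzyl)phosphonate F5. Deprotonation with NaH in THF and addition of a second portion of 3 should give the E-stilbene, rejoining the route at 4.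

Step 5. The risk is incomplete cleavage of one of the two methyl ethers, or air oxidation of the electron-rich catechol during quench and purification. The fallback is oxidative demethylation followed by reduction and sets out from 9. IBX in DMF at low temperature should oxidise each 2-methoxyphenol at the methoxy-bearing carbon, with loss of methanol, to give 5,5'-(ethane-1,2-diyl)bis(3-bromocyclohexa-3,5-diene-1,2-dione) F6. This is reduced in the same flask with aqueous Na2S2O4, returning at 11.

**Further compounds**
F1 | step 4 | 1,2-bis[3-methoxy-4-(methoxymethoxy)phenyl]ethane | COCOc1ccc(CCc2ccc(OCOC)c(OC)c2)cc1OC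
F2 | step 4 | 1,2-bis[3-bromo-5-methoxy-4-(methoxymethoxy)phenyl]ethane | COCOc1c(Br)cc(CCc2cc(Br)c(OCOC)c(OC)c2)cc1OC
F3 | step 2 | (4-benzyloxy-3-methoxyphenyl)methanol | COc1cc(CO)ccc1OCc1ccccc1
F4 | step 2 | 1-(benzyloxy)-4-(chloromethyl)-2-methoxybenzene | COc1cc(CCl)ccc1OCc1ccccc1
F5 | step 2 | diethyl (4-benzyloxy-3-methoxybenzyl)phosphonate | CCOP(=O)(Cc1ccc(OCc2ccccc2)c(OC)c1)OCC
F6 | step 5 | 5,5'-(ethane-1,2-diyl)bis(3-bromocyclohexa-3,5-diene-1,2-dione) | O=C1C(=O)C(Br)=CC(CCC2=CC(=O)C(=O)C(Br)=C2)=C1
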